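Giganteone A is an unsymmetrical dehydrodimer of malabaricone C. Its single inter-unit bond joins C-6 of the catechol ring of one unit (chain at C-1, OH at C-3 and C-4; the CH ortho to the chain) to C-3 of the 2-acylresorcinol ring of the other. The route rests on an anodic cross-dehydrogenative dimerisation of unprotected malabaricone C: oxidation reverses the polarity of one catechol ring (o-quinone) and the acylresorcinol ring of a second molecule adds to it, so that two normally nucleophilic arene carbons are joined with all eight phenols free. The precursor is the monomer itself, assembled in four steps from three commercial pieces.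

Key step: step 5

Assumption: the target has no stereocentre, and its biaryl axis carries only two ortho substituents (one alkyl, one OH) and is not configurationally stable; it is therefore treated as achiral and no stereochemical operation is planned.

Step 1
Reactants: 1 non-8-enoic acid
Product: 3 N-methoxy-N-methylnon-8-enamide, via 1-(non-8-enoyl)imidazole 2 (not isolated)
Conditions: CDI (1.1 equiv), CH2Cl2, rt, 1 h; then MeNH(OMe)·HCl (1.2 equiv), rt, 12 h
Reagents that add atoms: N,O-dimethylhydroxylamine hydrochloride, CNOC.Cl
Why: CDI amide coupling; the acid is activated as acylimidazole 2 (CO2 lost), and the liberated imidazole frees the amine from its hydrochloride for acyl substitution, while the remote terminal alkene is inert.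

Step 2
Reactants: 3 N-methoxy-N-methylnon-8-enamide; 4 1,3-dimethoxybenzene
Product: 7 1-(2,6-dimethoxyphenyl)non-8-en-1-one, via 2,6-dimethoxyphenyllithium 5 (not isolated), via lithium hemiaminal chelate 6 (not isolated)
Conditions: 4 (1.3 equiv), n-BuLi (1.25 equiv), THF, 0 °C → rt, 2 h; then 3, −78 → 0 °C; 1 M HCl quench
Reagents that add atoms: none
Why: Directed ortho-metalation at C-2 between the two methoxy groups followed by Weinreb ketone synthesis; the five-membered lithium chelate 6 survives until the acidic quench, so the ketone cannot be attacked a second time.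

Step 3
Reactants: 7 1-(2,6-dimethoxyphenyl)non-8-en-1-one; 8 4-bromo-1,2-dimethoxybenzene
Product: 10 9-(3,4-dimethoxyphenyl)-1-(2,6-dimethoxyphenyl)nonan-1-one, via B-alkyl-9-BBN borane 9 (not isolated)
Conditions: 9-BBN (1.2 equiv), THF, 0 °C → rt, 4 h; then 8 (1.0 equiv), Pd(dppf)Cl2 (5 mol %), 3 M aq. K3PO4 (3 equiv), DMF, 60 °C
Reagents that add atoms: none
Why: Anti-Markovnikov hydroboration of the terminal alkene by 9-BBN should be much faster than reduction of the hindered, doubly ortho-substituted aryl ketone, and the primary borane then undergoes B-alkyl Suzuki–Miyaura coupling with the aryl bromide.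

Step 4
Reactants: 10 9-(3,4-dimethoxyphenyl)-1-(2,6-dimethoxyphenyl)nonan-1-one
Product: 11 malabaricone C [1-(2,6-dihydroxyphenyl)-9-(3,4-dihydroxyphenyl)nonan-1-one]
Conditions: BBr3 (8 equiv), CH2Cl2, −78 °C → rt, N2; ice-water quench
Reagents that add atoms: none
Why: Lewis-acid ether cleavage (BBr3 demethylation); each ArO–Me is complexed by boron and bromide attacks the methyl group in an SN2 step, the ketone-chelated ortho ethers being the most readily cleaved, and hydrolysis of the aryl borates frees the four phenols.

Step 5
Reactants: 11 malabaricone C (two molecules)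
Product: 14 giganteone A, via malabaricone C o-quinone 12 (not isolated), via dienone Michael adduct 13 (not isolated)
Conditions: divided cell, graphite-felt anode, Pt cathode, controlled potential on the catechol wave (about +0.4 V vs Ag/AgCl expected, to be set from a voltammogram of 11), 0.1 M 11 in MeCN/0.2 M aq. sodium phosphate pH 7.5 (1:1), N2, 10 °C, about 0.6–0.7 F per mol of 11; then pH 3, EtOAc extraction; recovered 11 recycled
Reagents that add atoms: none
Why: At a potential on the catechol wave the 3,4-dihydroxyphenyl ring of 11 is oxidised (2 e−, 2 H+) to o-quinone 12, while the acylresorcinol ring, which should oxidise only at clearly higher potential, is untouched. In the pH 7.5 buffer the 2-acylresorcinol of a second molecule of 11 (a vinylogous acid, the aromatic counterpart of the 1,3-dicarbonyl enols normally used as traps) is the phenol ionised first, and its phenolate adds through ring carbon C-3 (ortho to one O, para to the other) in a 1,4-addition to C-6 of 12, the unsubstituted carbon β to the C-4 carbonyl and next to the chain; tautomerisation of both rings of adduct 13 gives 14 (EC sequence). The closest known reaction types are the anodic oxidation of catechols in the presence of enolic C-nucleophiles with Michael arylation of the o-quinone, and the oxidative B-ring-quinone/A-ring coupling of flavan-3-ols to dehydrodicatechins. No ring is closed and no stereocentre remains: the two sp3 carbons of 13 vanish on re-aromatisation, and the biaryl axis is not configurationally stable. The selectivities needed are the ring that is oxidised (set by the anode potential), the nucleophile that captures 12 (set by preferential ionisation of the more acidic acylresorcinol over the catechol; attack by the resorcinol ring of either 11 or 12 leads to the same skeleton after redox exchange with 11), and the site on 12 (C-1 carries the chain, so C-6 is the only open β-position, the normal site for carbon nucleophiles on 4-alkyl-o-quinones). Re-oxidation and oligomerisation of 14, which still has one free catechol and one free acylresorcinol, should be held back by the limited charge and recycling of the monomer, and the concentrated solution disfavours the intramolecular 14-membered alternative.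

Compound list
1 | non-8-enoic acid | C=CCCCCCCC(=O)O | starting material
2 | 1-(non-8-enoyl)imidazole (not isolated) | C=CCCCCCCC(=O)n1ccnc1 | intermediate
3 | N-methoxy-N-methylnon-8-enamide | C=CCCCCCCC(=O)N(C)OC | intermediate
4 | 1,3-dimethoxybenzene | COc1cccc(OC)c1 | starting material
5 | 2,6-dimethoxyphenyllithium (not isolated) | [Li]c1c(OC)cccc1OC | intermediate
6 | lithium 1-(2,6-dimethoxyphenyl)-1-[methoxy(methyl)amino]non-8-en-1-olate, chelated tetrahedral adduct, racemic (not isolated) | [Li]OC(CCCCCCC=C)(N(C)OC)c1c(OC)cccc1OC | intermediate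
7 | 1-(2,6-dimethoxyphenyl)non-8-en-1-one | C=CCCCCCCC(=O)c1c(OC)cccc1OC | intermediate
8 | 4-bromo-1,2-dimethoxybenzene | COc1ccc(Br)cc1OC | starting material
9 | 9-(9-borabicyclo[3.3.1]nonan-9-yl)-1-(2,6-dimethoxyphenyl)nonan-1-one (not isolated) | O=C(CCCCCCCCB1C2CCCC1CCC2)c1c(OC)cccc1OC | intermediate
10 | 9-(3,4-dimethoxyphenyl)-1-(2,6-dimethoxyphenyl)nonan-1-one (malabaricone C tetramethyl ether) | O=C(CCCCCCCCc1ccc(OC)c(OC)c1)c1c(OC)cccc1OC | intermediate
11 | malabaricone C, 1-(2,6-dihydroxyphenyl)-9-(3,4-dihydroxyphenyl)nonan-1-one | O=C(CCCCCCCCc1ccc(O)c(O)c1)c1c(O)cccc1O | intermediate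
12 | malabaricone C o-quinone, 4-[9-(2,6-dihydroxyphenyl)-9-oxononyl]cyclohexa-3,5-diene-1,2-dione (not isolated) | O=C(CCCCCCCCC1=CC(=O)C(=O)C=C1)c1c(O)cccc1O | intermediate
13 | dienone Michael adduct, the doubly non-aromatic tautomer of 14 with sp3 CH at both carbons of the new bond, configuration undefined and lost on tautomerisation (not isolated) | O=C(CCCCCCCCC1=CC(=O)C(O)=CC1C1C=CC(O)=C(C(=O)CCCCCCCCc2ccc(O)c(O)c2)C1=O)c1c(O)cccc1O | intermediate
14 | giganteone A | O=C(CCCCCCCCc1cc(O)c(O)cc1-c1ccc(O)c(C(=O)CCCCCCCCc2ccc(O)c(O)c2)c1O)c1c(O)cccc1O | target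

Total step count: 5
Longest linear sequence: 5 steps (1 → 3 → 7 → 10 → 11 → 14)

Steps most likely to fail

Step 5 (key step). Process at risk: the o-quinone may be captured by the wrong partner (a catechol ring, water, or a phenol oxygen instead of ring carbon C-3), or it may isomerise to a quinone methide through its benzylic CH2. The first-formed dimer may also be oxidised again and grow into oligomers. The fallback is a Suzuki–Miyaura biaryl synthesis with fixed roles, built from known chemistry; it sets out from borane 9 and ketone 7 and comes back to the route at 14. Borane 9 is coupled with an excess of commercial 1,2-dibromo-4,5-dimethoxybenzene (Pd(dppf)Cl2, aq. K3PO4, DMF, 60 °C) to give the mono-coupled 9-(2-bromo-4,5-dimethoxyphenyl)-1-(2,6-dimethoxyphenyl)nonan-1-one F1. Miyaura borylation (B2pin2, Pd(dppf)Cl2, KOAc, dioxane, 90 °C) should convert it into 9-[4,5-dimethoxy-2-(4,4,5,5-tetramethyl-1,3,2-dioxaborolan-2-yl)phenyl]-1-(2,6-dimethoxyphenyl)nonan-1-one F2. Separately, 7 is brominated with NBS (MeCN, 0 °C; substitution at the doubly activated C-3 is expected to outrun any reaction at the isolated alkene) to 1-(3-bromo-2,6-dimethoxyphenyl)non-8-en-1-one F3. Cross-coupling of F2 with F3 (Pd(OAc)2, SPhos, K3PO4, toluene/H2O, 90 °C) should give the biaryl 1-{3-[2-(9-(2,6-dimethoxyphenyl)-9-oxononyl)-4,5-dimethoxyphenyl]-2,6-dimethoxyphenyl}non-8-en-1-one F4. Hydroboration with 9-BBN gives its terminal B-alkyl-9-BBN borane F5, and B-alkyl coupling with 8 under the conditions of step 3 gives giganteone A octamethyl ether F6. BBr3 under the conditions of step 4 then demethylates it to 14.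

Step 3. Process at risk: 9-BBN may reduce the aryl ketone in competition with hydroboration, and the alkylpalladium intermediate may undergo β-hydride elimination while the electron-rich bromide adds slowly, so that protodeboronated or isomerised chain material results. The fallback replaces the C(sp3)–C(sp2) coupling by olefin cross-metathesis and hydrogenation. It sets out from 7: cross-metathesis with commercial 3,4-dimethoxystyrene (3 equiv, second-generation Ru benzylidene–NHC catalyst 5 mol %, CH2Cl2, 40 °C) should give (E)-9-(3,4-dimethoxyphenyl)-1-(2,6-dimethoxyphenyl)non-8-en-1-one F7, and hydrogenation (H2 1 atm, Pd/C, EtOAc, rt) comes back to the route at 10.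

Step 2. Process at risk: the hindered aryllithium may deprotonate the α-CH2 of the amide instead of adding, or the ortho-lithiation may be incomplete, so that amide is returned. The fallback replaces acyl substitution by addition to an aldehyde and oxidation. It sets out from 3 and 5: DIBAL-H (THF, −78 °C) reduces 3 to non-8-enal F8; addition of aryllithium 5 (THF, −78 °C), which for an aldehyde should be faster than enolisation, gives racemic 1-(2,6-dimethoxyphenyl)non-8-en-1-ol F9, and Dess–Martin oxidation (CH2Cl2, rt) comes back to the route at 7.

Further compounds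
F1 | step 5 | 9-(2-bromo-4,5-dimethoxyphenyl)-1-(2,6-dimethoxyphenyl)nonan-1-one | O=C(CCCCCCCCc1cc(OC)c(OC)cc1Br)c1c(OC)cccc1OC
F2 | step 5 | 9-[4,5-dimethoxy-2-(4,4,5,5-tetramethyl-1,3,2-dioxaborolan-2-yl)phenyl]-1-(2,6-dimethoxyphenyl)nonan-1-one | O=C(CCCCCCCCc1cc(OC)c(OC)cc1B2OC(C)(C)C(C)(C)O2)c1c(OC)cccc1OC
F3 | step 5 | 1-(3-bromo-2,6-dimethoxyphenyl)non-8-en-1-one | C=CCCCCCCC(=O)c1c(OC)ccc(Br)c1OC
F4 | step 5 | 1-{3-[2-(9-(2,6-dimethoxyphenyl)-9-oxononyl)-4,5-dimethoxyphenyl]-2,6-dimethoxyphenyl}non-8-en-1-one | O=C(CCCCCCCCc1cc(OC)c(OC)cc1-c1ccc(OC)c(C(=O)CCCCCCC=C)c1OC)c1c(OC)cccc1OC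
F5 | step 5 | terminal B-alkyl-9-BBN borane of F4 | O=C(CCCCCCCCc1cc(OC)c(OC)cc1-c1ccc(OC)c(C(=O)CCCCCCCCB2C3CCCC2CCC3)c1OC)c1c(OC)cccc1OC
F6 | step 5 | giganteone A octamethyl ether | O=C(CCCCCCCCc1cc(OC)c(OC)cc1-c1ccc(OC)c(C(=O)CCCCCCCCc2ccc(OC)c(OC)c2)c1OC)c1c(OC)cccc1OC
F7 | step 3 | (E)-9-(3,4-dimethoxyphenyl)-1-(2,6-dimethoxyphenyl)non-8-en-1-one | O=C(CCCCCC/C=C/c1ccc(OC)c(OC)c1)c1c(OC)cccc1OC
F8 | step 2 | non-8-enal | C=CCCCCCCC=O
F9 | step 2 | 1-(2,6-dimethoxyphenyl)non-8-en-1-ol (racemic) | C=CCCCCCCC(O)c1c(OC)cccc1OC
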